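**Strategy.** Ring A is never a starting material: it is delivered as an aryne and inserted between O1 and C4 of ring C, exploiting the fact that these two atoms are attached to the adjacent ring A carbons C8a and C4a. In one operation the alkoxide of an acyclic (S)-3-aryl-3-hydroxypropanenitrile adds to 5-benzyloxy-3-chlorobenzyne (O1–C8a) and the resulting aryl anion closes onto the nitrile carbon (C4–C4a), giving the 5-chloroflavanone with C2 intact. Chlorine steers the regiochemistry and is removed in the final hydrogenolysis. C3–OH and the C4–C6 bond to an 8-bromo-capped catechin are then set by epoxidation of the derived flav-3-ene and trans arylative opening.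

Key step: step 6

Remark on the chemistry: the target is read as a 5-deoxyflavan-3-ol (2R,3S,4S; 2,3-trans-3,4-trans) joined through C4 to C6 of (2R,3S)-catechin. Compounds 1, 7 and 14 are taken as commercial. The chlorine at C5 of the upper unit and the bromine at C8 of the lower unit are temporary control groups.

**Step 1**
Reactants: 1 4-(benzyloxy)phenol
Product: 2 4-(benzyloxy)-2-chlorophenol
Conditions: SO2Cl2 (1.0 equiv), i-Bu2NH (cat.), toluene, 70 °C
Reagents that add atoms: sulfuryl chloride, ClS(Cl)(=O)=O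
Why: Amine-catalysed electrophilic aromatic chlorination should go ortho to the free hydroxyl, which outranks the benzyloxy group as director while the para position is blocked.

**Step 2**
Reactants: 2 4-(benzyloxy)-2-chlorophenol
Product: 3 4-(benzyloxy)-2-bromo-6-chlorophenol
Conditions: NBS (1.05 equiv), i-Pr2NH (cat.), CH2Cl2, 0 °C
Reagents that add atoms: N-bromosuccinimide, O=C1CCC(=O)N1Br
Why: Electrophilic aromatic bromination should take the only remaining position ortho to the phenol.

**Step 3**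
Reactants: 3 4-(benzyloxy)-2-bromo-6-chlorophenol
Product: 6 4-(benzyloxy)-2-chloro-6-(trimethylsilyl)phenyl trifluoromethanesulfonate, via aryl silyl ether 4 (not isolated), via lithium phenolate 5 (not isolated)
Conditions: HMDS, THF, 70 °C; evaporate; n-BuLi, THF, −100 → −78 °C; then Tf2O, −78 °C → rt
Reagents that add atoms: hexamethyldisilazane, C[Si](C)(C)N[Si](C)(C)C; trifluoromethanesulfonic anhydride, O=S(=O)(OS(=O)(=O)C(F)(F)F)C(F)(F)F
Why: One-pot O-silylation, bromine–lithium exchange, retro-Brook (1,3 O-to-C silyl) rearrangement and O-triflation is the standard entry to 2-(trimethylsilyl)aryl triflates, and the C–Cl bond is meta to the transient C–Li bond so it cannot eliminate.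

**Step 4**
Reactants: 7 methyl 3,4-bis(benzyloxy)benzoate
Product: 8 3-[3,4-bis(benzyloxy)phenyl]-3-oxopropanenitrile
Conditions: MeCN, NaH (2 equiv), THF, 65 °C; then aq. HCl
Reagents that add atoms: acetonitrile, CC#N
Why: Claisen-type condensation of the acetonitrile anion with a non-enolisable aryl ester is driven to completion by deprotonation of the acidic β-ketonitrile.

**Step 5**
Reactants: 8 3-[3,4-bis(benzyloxy)phenyl]-3-oxopropanenitrile
Product: 9 (S)-3-[3,4-bis(benzyloxy)phenyl]-3-hydroxypropanenitrile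
Conditions: RuCl[(S,S)-TsDPEN](p-cymene) (1 mol %), HCO2H/Et3N (5:2), 30 °C
Reagents that add atoms: none
Why: Noyori–Ikariya asymmetric transfer hydrogenation of an aryl ketone with the (S,S)-diamine ligand should deliver hydride to the face that gives the (S)-carbinol (aryl as the large group), which fixes the future C2 (S here, R in the target only because the CIP priorities change).

**Step 6**
Reactants: 9 (S)-3-[3,4-bis(benzyloxy)phenyl]-3-hydroxypropanenitrile; 6 4-(benzyloxy)-2-chloro-6-(trimethylsilyl)phenyl trifluoromethanesulfonate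
Product: 13 (2S)-7-(benzyloxy)-2-[3,4-bis(benzyloxy)phenyl]-5-chlorochroman-4-one, via aryne 10 (not isolated), via aryl anion 11 (not isolated), via cyclic ketimine 12 (not isolated)
Conditions: NaH (1.05 equiv), THF, 0 °C; then 6 (1.5 equiv), KF, 18-crown-6, THF, 0 °C → rt; then 1 M HCl, THF, rt
Reagents that add atoms: water, O
Why: Proposed new method: the sodium alkoxide of 9 should add to aryne 10 (released from 6 by fluoride) at the aryne carbon remote from chlorine, because the C–Cl bond distorts the aryne and stabilises the negative charge developing at the adjacent carbon, so O1 bonds to C8a and the aryl anion 11 sits at C4a. This anion then adds to the nitrile carbon in a 6-exo-dig closure of ring C, giving the N-metallated ketimine, which the acidic quench protonates to 12 and hydrolyses to 13. The closest known reaction type is the aryne annulation in which a phenoxide or anilide adds to the aryne and the aryl anion is captured by an ortho ester, ketone or nitrile (xanthone, acridone and 9-aminoacridine syntheses); the extension to an aliphatic alkoxide is the unprecedented element. No stereocentre is created: C2 is carried over from 9 because no bond to it is broken, and the metallated ketimine keeps C3 non-enolised, so ring opening by β-elimination of the aryloxide (the racemisation path of flavanones) is avoided until the acidic work-up. The step needs regioselectivity, secured by the chlorine at the future C5, and chemoselectivity of the aryl anion for C≡N over proton abstraction from C3–H2 or loss of chloride; the proton-free medium (preformed alkoxide, THF) and the slower β-elimination of ortho-chloroaryl anions compared with bromo or sulfonyloxy analogues are relied upon.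

**Step 7**
Reactants: 14 (+)-catechin
Product: 15 (2R,3S)-5,7-bis(benzyloxy)-2-[3,4-bis(benzyloxy)phenyl]chroman-3-ol
Conditions: BnBr (4.4 equiv), K2CO3, DMF, 0 °C → rt
Reagents that add atoms: benzyl bromide, BrCc1ccccc1
Why: In this Williamson etherification carbonate deprotonates only the four phenols, so the secondary 3-hydroxyl should stay free.

**Step 8**
Reactants: 15 (2R,3S)-5,7-bis(benzyloxy)-2-[3,4-bis(benzyloxy)phenyl]chroman-3-ol
Product: 16 (2R,3S)-5,7-bis(benzyloxy)-2-[3,4-bis(benzyloxy)phenyl]-8-bromochroman-3-ol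
Conditions: NBS (1.0 equiv), CH2Cl2, −78 °C → rt
Reagents that add atoms: N-bromosuccinimide, O=C1CCC(=O)N1Br
Why: Electrophilic aromatic bromination of the phloroglucinol-type ring should occur at C8, the less hindered of its two free positions, which leaves C6 as the only nucleophilic site.

**Step 9**
Reactants: 13 (2S)-7-(benzyloxy)-2-[3,4-bis(benzyloxy)phenyl]-5-chlorochroman-4-one
Product: 18 (2S)-7-(benzyloxy)-2-[3,4-bis(benzyloxy)phenyl]-5-chloro-2H-chromene, via flavan-4-ol 17 (not isolated)
Conditions: NaBH4, THF/MeOH, 0 °C; solvent exchange; PPTS (cat.), toluene, 60 °C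
Reagents that add atoms: none
Why: Hydride reduction of the ketone (expected mainly to the cis alcohol) and acid-catalysed E1 dehydration through the C4 benzylic cation, stabilised by O1 and the para 7-benzyloxy group, should give the 2H-chromene without touching any bond to C2.

**Step 10**
Reactants: 18 (2S)-7-(benzyloxy)-2-[3,4-bis(benzyloxy)phenyl]-5-chloro-2H-chromene; 16 (2R,3S)-5,7-bis(benzyloxy)-2-[3,4-bis(benzyloxy)phenyl]-8-bromochroman-3-ol
Product: 20 (2R,3S,4R)-7-(benzyloxy)-2-[3,4-bis(benzyloxy)phenyl]-4-{(2R,3S)-5,7-bis(benzyloxy)-2-[3,4-bis(benzyloxy)phenyl]-8-bromo-3-hydroxychroman-6-yl}-5-chlorochroman-3-ol, via epoxide 19 (not isolated)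
Conditions: DMDO, acetone/CH2Cl2, −40 → 0 °C; evaporate cold; then 16 (1.5 equiv), BF3·OEt2 (0.2 equiv), CH2Cl2, −78 → −30 °C
Reagents that add atoms: dimethyldioxirane, CC1(C)OO1
Why: DMDO should epoxidise the styrenic C3=C4 bond anti to the C2 aryl group (fixing C3), and BF3-promoted Friedel–Crafts opening of the benzylic epoxide at C4 by C6 of 16 should occur with inversion, anti to the C3 oxygen (fixing C4), giving the 2,3-trans-3,4-trans unit (C4 is R by CIP here only because of the chlorine; the arrangement is that of 4S in the target).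

**Step 11**
Reactants: 20 (2R,3S,4R)-7-(benzyloxy)-2-[3,4-bis(benzyloxy)phenyl]-4-{(2R,3S)-5,7-bis(benzyloxy)-2-[3,4-bis(benzyloxy)phenyl]-8-bromo-3-hydroxychroman-6-yl}-5-chlorochroman-3-ol
Product: 21 (2R,3S,4S)-2-(3,4-dihydroxyphenyl)-4-[(2R,3S)-2-(3,4-dihydroxyphenyl)-3,5,7-trihydroxychroman-6-yl]chroman-3,7-diol (CNP0141631.1)
Conditions: H2 (1 atm), Pd(OH)2/C, NaOAc, THF/MeOH/H2O, rt
Reagents that add atoms: none
Why: Catalytic hydrogenolysis should remove the seven O-benzyl groups and, by hydrodehalogenation with acetate as acid scavenger, the C8 bromine of the lower unit and the C5 chlorine of the upper unit, leaving all five stereocentres untouched.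

**Compound list**

1 | 4-(benzyloxy)phenol | Oc1ccc(OCc2ccccc2)cc1 | starting material
2 | 4-(benzyloxy)-2-chlorophenol | Oc1ccc(OCc2ccccc2)cc1Cl | intermediate
3 | 4-(benzyloxy)-2-bromo-6-chlorophenol | Oc1c(Br)cc(OCc2ccccc2)cc1Cl | intermediate
4 | [4-(benzyloxy)-2-bromo-6-chlorophenoxy]trimethylsilane | C[Si](C)(C)Oc1c(Br)cc(OCc2ccccc2)cc1Cl | intermediate
5 | lithium 4-(benzyloxy)-2-chloro-6-(trimethylsilyl)phenolate | [Li+].[O-]c1c(Cl)cc(OCc2ccccc2)cc1[Si](C)(C)C | intermediate
6 | 4-(benzyloxy)-2-chloro-6-(trimethylsilyl)phenyl trifluoromethanesulfonate | C[Si](C)(C)c1cc(OCc2ccccc2)cc(Cl)c1OS(=O)(=O)C(F)(F)F | intermediate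
7 | methyl 3,4-bis(benzyloxy)benzoate | COC(=O)c1ccc(OCc2ccccc2)c(OCc2ccccc2)c1 | starting material
8 | 3-[3,4-bis(benzyloxy)phenyl]-3-oxopropanenitrile | N#CCC(=O)c1ccc(OCc2ccccc2)c(OCc2ccccc2)c1 | intermediate
9 | (S)-3-[3,4-bis(benzyloxy)phenyl]-3-hydroxypropanenitrile | N#CC[C@H](O)c1ccc(OCc2ccccc2)c(OCc2ccccc2)c1 | intermediate
10 | 5-(benzyloxy)-3-chlorobenzyne | ClC1=CC(OCc2ccccc2)=CC#C1 | intermediate
11 | (S)-3-[5-(benzyloxy)-3-chloro-2-sodiophenoxy]-3-[3,4-bis(benzyloxy)phenyl]propanenitrile (aryl anion, sodium salt) | [Na+].N#CC[C@H](OC1=CC(OCc2ccccc2)=CC(Cl)=[C-]1)c1ccc(OCc2ccccc2)c(OCc2ccccc2)c1 | intermediate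
12 | (2S)-7-(benzyloxy)-2-[3,4-bis(benzyloxy)phenyl]-5-chlorochroman-4-imine | C(c1ccccc1)Oc1cc(Cl)c2c(c1)O[C@H](c1ccc(OCc3ccccc3)c(OCc3ccccc3)c1)CC2=N | intermediate
13 | (2S)-7-(benzyloxy)-2-[3,4-bis(benzyloxy)phenyl]-5-chlorochroman-4-one | C(c1ccccc1)Oc1cc(Cl)c2c(c1)O[C@H](c1ccc(OCc3ccccc3)c(OCc3ccccc3)c1)CC2=O | intermediate
14 | (+)-catechin, (2R,3S)-2-(3,4-dihydroxyphenyl)chroman-3,5,7-triol | Oc1cc(O)c2C[C@H](O)[C@@H](c3ccc(O)c(O)c3)Oc2c1 | starting material
15 | (2R,3S)-5,7-bis(benzyloxy)-2-[3,4-bis(benzyloxy)phenyl]chroman-3-ol | C(c1ccccc1)Oc1cc(OCc3ccccc3)c2C[C@H](O)[C@@H](c3ccc(OCc4ccccc4)c(OCc4ccccc4)c3)Oc2c1 | intermediate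
16 | (2R,3S)-5,7-bis(benzyloxy)-2-[3,4-bis(benzyloxy)phenyl]-8-bromochroman-3-ol | C(c1ccccc1)Oc1cc(OCc3ccccc3)c2C[C@H](O)[C@@H](c3ccc(OCc4ccccc4)c(OCc4ccccc4)c3)Oc2c1Br | intermediate
17 | (2S,4S)-7-(benzyloxy)-2-[3,4-bis(benzyloxy)phenyl]-5-chlorochroman-4-ol (expected major, 2,4-cis) | C(c1ccccc1)Oc1cc(Cl)c2c(c1)O[C@H](c1ccc(OCc3ccccc3)c(OCc3ccccc3)c1)C[C@@H]2O | intermediate
18 | (2S)-7-(benzyloxy)-2-[3,4-bis(benzyloxy)phenyl]-5-chloro-2H-chromene | C(c1ccccc1)Oc1cc(Cl)c2c(c1)O[C@H](c1ccc(OCc3ccccc3)c(OCc3ccccc3)c1)C=C2 | intermediate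
19 | (2R,3S,4S)-7-(benzyloxy)-2-[3,4-bis(benzyloxy)phenyl]-5-chloro-3,4-epoxychroman (epoxide trans to the 2-aryl group) | C(c1ccccc1)Oc1cc(Cl)c2c(c1)O[C@H](c1ccc(OCc3ccccc3)c(OCc3ccccc3)c1)[C@H]3O[C@@H]23 | intermediate
20 | (2R,3S,4R)-7-(benzyloxy)-2-[3,4-bis(benzyloxy)phenyl]-4-{(2R,3S)-5,7-bis(benzyloxy)-2-[3,4-bis(benzyloxy)phenyl]-8-bromo-3-hydroxychroman-6-yl}-5-chlorochroman-3-ol | C(c1ccccc1)Oc1cc(Cl)c2c(c1)O[C@H](c1ccc(OCc3ccccc3)c(OCc3ccccc3)c1)[C@@H](O)[C@@H]2c1c(OCc3ccccc3)c(Br)c2c(c1OCc3ccccc3)C[C@H](O)[C@@H](c1ccc(OCc3ccccc3)c(OCc3ccccc3)c1)O2 | intermediate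
21 | (2R,3S,4S)-2-(3,4-dihydroxyphenyl)-4-[(2R,3S)-2-(3,4-dihydroxyphenyl)-3,5,7-trihydroxychroman-6-yl]chroman-3,7-diol | Oc1ccc2c(c1)O[C@H](c1ccc(O)c(O)c1)[C@@H](O)[C@@H]2c1c(O)cc2c(c1O)C[C@H](O)[C@@H](c1ccc(O)c(O)c1)O2 | target

**Step count.** Total: 11 steps. Longest linear sequence: 7 steps (steps 1, 2, 3, 6, 9, 10, 11).

**Steps most likely to fail**

Step 6 (proposed new method). The ortho-chloroaryl anion may be quenched by proton transfer from C3–H2 (followed by β-elimination of the aryloxide), or may lose chloride before it reaches the nitrile; the alkoxide may also add with incomplete regioselectivity. The fallback makes the two bonds one at a time by known chemistry. It sets out from 8: transfer hydrogenation with RuCl[(R,R)-TsDPEN](p-cymene) and HCO2H/Et3N should give (R)-3-[3,4-bis(benzyloxy)phenyl]-3-hydroxypropanenitrile F1. Mitsunobu etherification (PPh3, DIAD, THF) with 3-(benzyloxy)-5-chlorophenol F2 (from commercial 5-chlorobenzene-1,3-diol, BnBr, K2CO3) should proceed with inversion to (S)-3-[3-(benzyloxy)-5-chlorophenoxy]-3-[3,4-bis(benzyloxy)phenyl]propanenitrile F3. Intramolecular Houben–Hoesch acylation (TfOH, CH2Cl2, 0 °C), expected para to the benzyloxy group, should give ketimine 12, and aqueous hydrolysis returns to the route at 13.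

Step 10. The labile 3,4-epoxide may rearrange by hydride shift to the flavan-3-one or oligomerise before it is captured at the hindered C6 of 16, and the facial selectivity of the epoxidation may be incomplete. The fallback sets out from 18: Upjohn dihydroxylation (OsO4 cat., NMO, acetone/H2O), anti to the 2-aryl group, should give the isolable (2R,3S,4S)-7-(benzyloxy)-2-[3,4-bis(benzyloxy)phenyl]-5-chlorochroman-3,4-diol F4. Ionisation of its benzylic 4-hydroxyl with BF3·OEt2 in the presence of 16 (CH2Cl2, −78 → 0 °C) and capture of the cation trans to the 3-hydroxyl returns to the route at 20.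

Step 11. Hydrodechlorination may stay incomplete and halide may poison the catalyst, leaving chlorinated or partly benzylated material, while forcing conditions risk hydrogenolysis of the benzylic C2–O1 bonds. The fallback separates the two tasks. It sets out from 20: homogeneous transfer hydrodehalogenation (Pd(OAc)2, P(t-Bu)3, HCO2Na, DMF, 80 °C) should give the halogen-free hepta-O-benzyl ether (2R,3S,4S)-7-(benzyloxy)-2-[3,4-bis(benzyloxy)phenyl]-4-{(2R,3S)-5,7-bis(benzyloxy)-2-[3,4-bis(benzyloxy)phenyl]-3-hydroxychroman-6-yl}chroman-3-ol F5. Plain hydrogenolysis (H2, Pd(OH)2/C, THF/MeOH) then returns to the route at 21.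

**Further compounds**

F1 | step 6 | (R)-3-[3,4-bis(benzyloxy)phenyl]-3-hydroxypropanenitrile | N#CC[C@@H](O)c1ccc(OCc2ccccc2)c(OCc2ccccc2)c1
F2 | step 6 | 3-(benzyloxy)-5-chlorophenol | Oc1cc(Cl)cc(OCc2ccccc2)c1
F3 | step 6 | (S)-3-[3-(benzyloxy)-5-chlorophenoxy]-3-[3,4-bis(benzyloxy)phenyl]propanenitrile | N#CC[C@H](Oc1cc(Cl)cc(OCc2ccccc2)c1)c1ccc(OCc2ccccc2)c(OCc2ccccc2)c1
F4 | step 10 | (2R,3S,4S)-7-(benzyloxy)-2-[3,4-bis(benzyloxy)phenyl]-5-chlorochroman-3,4-diol | C(c1ccccc1)Oc1cc(Cl)c2c(c1)O[C@H](c1ccc(OCc3ccccc3)c(OCc3ccccc3)c1)[C@@H](O)[C@H]2O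
F5 | step 11 | (2R,3S,4S)-7-(benzyloxy)-2-[3,4-bis(benzyloxy)phenyl]-4-{(2R,3S)-5,7-bis(benzyloxy)-2-[3,4-bis(benzyloxy)phenyl]-3-hydroxychroman-6-yl}chroman-3-ol | C(c1ccccc1)Oc1ccc2c(c1)O[C@H](c1ccc(OCc3ccccc3)c(OCc3ccccc3)c1)[C@@H](O)[C@@H]2c1c(OCc3ccccc3)cc2c(c1OCc3ccccc3)C[C@H](O)[C@@H](c1ccc(OCc3ccccc3)c(OCc3ccccc3)c1)O2
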